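A direct plan would build the hydroxymethyl ketone A1 from resorcinol in five steps, ending with a carbene-catalysed addition of a salicylaldehyde to formaldehyde. It would then join A1 and protected vanillin as the seven-membered cyclic acetal A2 and contract A2 with a chiral acid to the protected dihydroflavonol A3.
Its weakest steps would be:
(a) the hydroxymethylation of the aldehyde: the formyl group is chelated and flanked by two oxygens, so the Breslow intermediate would form slowly while formaldehyde self-condenses, and five steps would have added only a prenyl group, one oxygen and two carbons to resorcinol;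
(b) the closure of A2 by double transacetalisation: a medium ring closed under equilibrium control through a chelated phenol oxygen, with nothing to disfavour open-chain or oligomeric acetals and with three acid-labile acetals already present;
(c) the ring contraction of A2 to A3: a reaction type without precedent would have to set both stereocentres on the most advanced material, where any ionisation outside the chiral ion pair gives racemate and the cation can also lose a proton or close to a five-membered ring.

Plan of the new route. The retrosynthesis cuts C3–OH first (enolate oxidation), then C2–C1′, which detaches ring B and leaves an achiral chromone made of rings A and C. The pyranone is cut at O1–C2 and C2–C3 to an o-hydroxyacetophenone and a one-carbon amide acetal, and the C6–prenyl bond is traced back to a prenyl ether on the future O1. In the forward sense ring A is bought, ring C is closed on it as a flat 4-pyranone, and ring B is attached last. This is possible because C2 carries ring B and is also the β-carbon of the C4 ketone (O1–C2–C3–C4=O), so the 2,3-dehydro compound is a vinylogous ester that accepts an aryl nucleophile at C2. It is also possible because C6 is para to C8a–O1, so two [3,3] shifts carry a prenyl group from O1 to C6 and to no other carbon. No hydroxymethyl ketone, medium-ring acetal or acetal shift occurs; C2 is set by a catalyst in a known reaction type, and C3 follows from C2.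

Key step: step 7

Remark: the (R)-ligand in step 7 is assumed to give the (2S)-ketone, by analogy with the sense of induction of this ligand class on cyclic enones; if a test on the chromone shows the opposite sense, the (S)-ligand is used and nothing else changes.

Step 1
Reactants: 1 1-(2,4,6-trihydroxyphenyl)ethan-1-one (2′,4′,6′-trihydroxyacetophenone, commercial monohydrate dried azeotropically with toluene)
Product: 2 1-[2-hydroxy-4,6-bis(triisopropylsilyloxy)phenyl]ethan-1-one
Conditions: i-Pr3SiCl (2.1 equiv), imidazole (4.5 equiv), DMF, 0 °C → rt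
Reagents that add atoms: chlorotri(propan-2-yl)silane (i-Pr3SiCl), CC(C)[Si](Cl)(C(C)C)C(C)C
Why: Silyl ether formation at the para OH and one ortho OH, after which the last ortho OH is locked in a hydrogen bond to the ketone and silylation should stop, leaving free the oxygen that becomes O1.

Step 2
Reactants: 2 1-[2-hydroxy-4,6-bis(triisopropylsilyloxy)phenyl]ethan-1-one; 3 3-methylbut-2-en-1-ol (prenol)
Product: 4 1-[2-(3-methylbut-2-en-1-yloxy)-4,6-bis(triisopropylsilyloxy)phenyl]ethan-1-one
Conditions: PPh3 (1.5 equiv), DIAD (1.5 equiv), THF, 0 °C → rt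
Reagents that add atoms: none
Why: Mitsunobu etherification at the primary carbon of prenol under neutral conditions, with the chelated phenol as pronucleophile and no base that could cleave the aryl silyl ethers.

Step 3
Reactants: 4 1-[2-(3-methylbut-2-en-1-yloxy)-4,6-bis(triisopropylsilyloxy)phenyl]ethan-1-one
Product: 7 1-[6-hydroxy-3-(3-methylbut-2-en-1-yl)-2,4-bis(triisopropylsilyloxy)phenyl]ethan-1-one, via ortho-dienone 5 (not isolated), via para-dienone 6 (not isolated)
Conditions: PhNEt2, 200 °C, sealed tube, argon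
Reagents that add atoms: none
Why: para-Claisen–Cope rearrangement, in which a [3,3] shift to the only free ortho carbon gives dienone 5 with a 1,1-dimethylallyl group, a second [3,3] (Cope) shift to the para carbon between the two silyloxy groups (the future C6) gives dienone 6 with the normal prenyl group, and enolisation gives the phenol; the other ortho carbon carries the acetyl group, so no regioisomer can form, and the released OH is the future O1.

Step 4
Reactants: 7 1-[6-hydroxy-3-(3-methylbut-2-en-1-yl)-2,4-bis(triisopropylsilyloxy)phenyl]ethan-1-one; 8 N,N-dimethylformamide dimethyl acetal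
Product: 10 6-(3-methylbut-2-en-1-yl)-5,7-bis(triisopropylsilyloxy)-4H-chromen-4-one, via enaminone 9 (not isolated)
Conditions: 8 (3 equiv), PhMe, 90 °C; evaporate; AcOH (5 equiv), PhMe, 60 °C
Reagents that add atoms: none
Why: Condensation of the methyl ketone with the amide acetal gives enaminone 9, and acid-promoted 6-endo-trig addition of the only free phenol oxygen to its β-carbon with loss of dimethylamine closes ring C as the 4-pyranone (standard chromone synthesis); because only the OH para to the prenyl group is free, only the 6-prenyl isomer can form.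

Step 5
Reactants: 11 4-bromo-2-methoxyphenol
Product: 12 (4-bromo-2-methoxyphenoxy)triisopropylsilane
Conditions: i-Pr3SiCl (1.2 equiv), imidazole (2.5 equiv), DMF, rt
Reagents that add atoms: chlorotri(propan-2-yl)silane (i-Pr3SiCl), CC(C)[Si](Cl)(C(C)C)C(C)C
Why: Phenol silylation, so that ring B carries the same fluoride-labile group as ring A and no phenoxide para to C2 can arise under the basic conditions of step 8.

Step 6
Reactants: 12 (4-bromo-2-methoxyphenoxy)triisopropylsilane
Product: 15 [3-methoxy-4-(triisopropylsilyloxy)phenyl]boronic acid, via aryllithium 13 (not isolated), via lithium triisopropoxyborate 14 (not isolated)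
Conditions: n-BuLi (1.1 equiv), THF, −78 °C; B(OiPr)3 (1.5 equiv), −78 °C → rt; 1 M HCl to pH 5, 0 °C
Reagents that add atoms: triisopropyl borate, CC(C)OB(OC(C)C)OC(C)C (boron); water, O (the two OH groups on boron)
Why: Bromine–lithium exchange, borylation with the trialkyl borate and mild hydrolysis; the lithium sits para to the silyloxy group, so no retro-Brook silyl shift is possible.

Step 7
Reactants: 10 6-(3-methylbut-2-en-1-yl)-5,7-bis(triisopropylsilyloxy)-4H-chromen-4-one; 15 [3-methoxy-4-(triisopropylsilyloxy)phenyl]boronic acid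
Product: 16 (2S)-2-[3-methoxy-4-(triisopropylsilyloxy)phenyl]-6-(3-methylbut-2-en-1-yl)-5,7-bis(triisopropylsilyloxy)-2,3-dihydro-4H-chromen-4-one
Conditions: 15 (2 equiv), Pd(OCOCF3)2 (5 mol%), (R)-4-tert-butyl-2-(pyridin-2-yl)-4,5-dihydro-1,3-oxazole [(R)-t-BuPyOx] (6 mol%), NH4PF6 (30 mol%), H2O (5 equiv), ClCH2CH2Cl, 60 °C
Reagents that add atoms: none
Why: Enantioselective conjugate addition of an arylboronic acid to a chromone catalysed by divalent palladium, a known reaction type for this substrate class: transmetalation gives a cationic aryl–palladium pyridine-oxazoline complex, the C2=C3 bond of 10 coordinates, the aryl group migrates to C2 in the enantio-determining syn insertion, and water protonates the C3-bound palladium enolate and regenerates the catalyst. No ring is closed here: ring C is already in place as a flat pyranone, and the step joins ring B to it through the C2–C1′ bond. The one new stereocentre, C2, is set by the ligand, whose tert-butyl group blocks one face of the coordinated enone; (2S) in 16 is the spatial arrangement of (2R) in the target, the descriptor changing only once C3 carries oxygen. The step needs attack at C2, preference for the enone over the prenyl alkene, and protonation of the palladium enolate before it can open ring C. C2 is the only electrophilic alkene carbon (terminus of the vinylogous ester), the trisubstituted prenyl alkene is unactivated and shielded by two silyloxy groups, and after syn insertion the C2–H is anti to palladium, so β-hydride elimination to the flavone should not compete. The precursors are an achiral bicyclic enone and a simple arylboronic acid, whereas the product contains every carbon of the target and its C2 configuration.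

Step 8
Reactants: 16 (2S)-2-[3-methoxy-4-(triisopropylsilyloxy)phenyl]-6-(3-methylbut-2-en-1-yl)-5,7-bis(triisopropylsilyloxy)-2,3-dihydro-4H-chromen-4-one
Product: 18 (2R,3R)-3-hydroxy-2-[3-methoxy-4-(triisopropylsilyloxy)phenyl]-6-(3-methylbut-2-en-1-yl)-5,7-bis(triisopropylsilyloxy)-2,3-dihydro-4H-chromen-4-one, via sodium enolate 17 (not isolated)
Conditions: NaN(SiMe3)2 (1.15 equiv), THF, −78 °C; (±)-trans-3-phenyl-2-(phenylsulfonyl)oxaziridine (1.4 equiv), −78 °C; AcOH quench at −78 °C
Reagents that add atoms: (±)-trans-3-phenyl-2-(phenylsulfonyl)oxaziridine, O=S(=O)(c1ccccc1)N1OC1c1ccccc1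
Why: Enolate hydroxylation with an N-sulfonyloxaziridine, in which oxygen is delivered to C3 on the face opposite the C2 aryl group to give the 2,3-trans (2R,3R) isomer, which is also the more stable one; β-elimination of the O1 aryloxide should be slow at −78 °C because the endocyclic C2–O1 bond lies near the nodal plane of the enolate, and the oxaziridine leaves the prenyl alkene untouched.

Step 9
Reactants: 18 (2R,3R)-3-hydroxy-2-[3-methoxy-4-(triisopropylsilyloxy)phenyl]-6-(3-methylbut-2-en-1-yl)-5,7-bis(triisopropylsilyloxy)-2,3-dihydro-4H-chromen-4-one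
Product: 19 (2R,3R)-3,5,7-trihydroxy-2-(4-hydroxy-3-methoxyphenyl)-6-(3-methylbut-2-en-1-yl)-2,3-dihydro-4H-chromen-4-one
Conditions: Bu4NF (3.6 equiv), AcOH (4 equiv), THF, 0 °C → rt; pH 5 phosphate buffer work-up
Reagents that add atoms: none
Why: Fluoride cleavage of the three aryl silyl ethers, buffered with acetic acid so that each phenoxide is protonated as it forms and neither ring opening at C2 nor enolisation at C3 can take place; no acid strong enough to cyclise the prenyl group onto a neighbouring phenol is present.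

**Compound list**
1 | 1-(2,4,6-trihydroxyphenyl)ethan-1-one | CC(=O)c1c(O)cc(O)cc1O | starting material
2 | 1-[2-hydroxy-4,6-bis(triisopropylsilyloxy)phenyl]ethan-1-one | CC(=O)c1c(O)cc(O[Si](C(C)C)(C(C)C)C(C)C)cc1O[Si](C(C)C)(C(C)C)C(C)C | intermediate
3 | 3-methylbut-2-en-1-ol | CC(C)=CCO | starting material
4 | 1-[2-(3-methylbut-2-en-1-yloxy)-4,6-bis(triisopropylsilyloxy)phenyl]ethan-1-one | CC(=O)c1c(OCC=C(C)C)cc(O[Si](C(C)C)(C(C)C)C(C)C)cc1O[Si](C(C)C)(C(C)C)C(C)C | intermediate
5 | 2-acetyl-6-(2-methylbut-3-en-2-yl)-3,5-bis(triisopropylsilyloxy)cyclohexa-2,4-dien-1-one (ortho-dienone, racemic) | CC(=O)C1=C(O[Si](C(C)C)(C(C)C)C(C)C)C=C(O[Si](C(C)C)(C(C)C)C(C)C)C(C(C)(C)C=C)C1=O | intermediate (not isolated)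
6 | 2-acetyl-4-(3-methylbut-2-en-1-yl)-3,5-bis(triisopropylsilyloxy)cyclohexa-2,5-dien-1-one (para-dienone) | CC(=O)C1=C(O[Si](C(C)C)(C(C)C)C(C)C)C(CC=C(C)C)C(O[Si](C(C)C)(C(C)C)C(C)C)=CC1=O | intermediate (not isolated)
7 | 1-[6-hydroxy-3-(3-methylbut-2-en-1-yl)-2,4-bis(triisopropylsilyloxy)phenyl]ethan-1-one | CC(=O)c1c(O)cc(O[Si](C(C)C)(C(C)C)C(C)C)c(CC=C(C)C)c1O[Si](C(C)C)(C(C)C)C(C)C | intermediate
8 | N,N-dimethylformamide dimethyl acetal | COC(OC)N(C)C | starting material
9 | (E)-3-(dimethylamino)-1-[6-hydroxy-3-(3-methylbut-2-en-1-yl)-2,4-bis(triisopropylsilyloxy)phenyl]prop-2-en-1-one | CN(C)/C=C/C(=O)c1c(O)cc(O[Si](C(C)C)(C(C)C)C(C)C)c(CC=C(C)C)c1O[Si](C(C)C)(C(C)C)C(C)C | intermediate (not isolated)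
10 | 6-(3-methylbut-2-en-1-yl)-5,7-bis(triisopropylsilyloxy)-4H-chromen-4-one | O=c1ccoc2cc(O[Si](C(C)C)(C(C)C)C(C)C)c(CC=C(C)C)c(O[Si](C(C)C)(C(C)C)C(C)C)c12 | intermediate
11 | 4-bromo-2-methoxyphenol | COc1cc(Br)ccc1O | starting material
12 | (4-bromo-2-methoxyphenoxy)triisopropylsilane | COc1cc(Br)ccc1O[Si](C(C)C)(C(C)C)C(C)C | intermediate
13 | [3-methoxy-4-(triisopropylsilyloxy)phenyl]lithium | [Li]c1ccc(O[Si](C(C)C)(C(C)C)C(C)C)c(OC)c1 | intermediate (not isolated)
14 | lithium triisopropoxy[3-methoxy-4-(triisopropylsilyloxy)phenyl]borate | [Li+].COc1cc([B-](OC(C)C)(OC(C)C)OC(C)C)ccc1O[Si](C(C)C)(C(C)C)C(C)C | intermediate (not isolated)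
15 | [3-methoxy-4-(triisopropylsilyloxy)phenyl]boronic acid | COc1cc(B(O)O)ccc1O[Si](C(C)C)(C(C)C)C(C)C | intermediate
16 | (2S)-2-[3-methoxy-4-(triisopropylsilyloxy)phenyl]-6-(3-methylbut-2-en-1-yl)-5,7-bis(triisopropylsilyloxy)-2,3-dihydro-4H-chromen-4-one | COc1cc([C@H]2Oc3cc(O[Si](C(C)C)(C(C)C)C(C)C)c(CC=C(C)C)c(O[Si](C(C)C)(C(C)C)C(C)C)c3C(=O)C2)ccc1O[Si](C(C)C)(C(C)C)C(C)C | intermediate
17 | sodium (2S)-2-[3-methoxy-4-(triisopropylsilyloxy)phenyl]-6-(3-methylbut-2-en-1-yl)-5,7-bis(triisopropylsilyloxy)-2H-chromen-4-olate | COc1cc([C@H]2Oc3cc(O[Si](C(C)C)(C(C)C)C(C)C)c(CC=C(C)C)c(O[Si](C(C)C)(C(C)C)C(C)C)c3C(O[Na])=C2)ccc1O[Si](C(C)C)(C(C)C)C(C)C | intermediate (not isolated)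
18 | (2R,3R)-3-hydroxy-2-[3-methoxy-4-(triisopropylsilyloxy)phenyl]-6-(3-methylbut-2-en-1-yl)-5,7-bis(triisopropylsilyloxy)-2,3-dihydro-4H-chromen-4-one | COc1cc([C@H]2Oc3cc(O[Si](C(C)C)(C(C)C)C(C)C)c(CC=C(C)C)c(O[Si](C(C)C)(C(C)C)C(C)C)c3C(=O)[C@@H]2O)ccc1O[Si](C(C)C)(C(C)C)C(C)C | intermediate
19 | (2R,3R)-3,5,7-trihydroxy-2-(4-hydroxy-3-methoxyphenyl)-6-(3-methylbut-2-en-1-yl)-2,3-dihydro-4H-chromen-4-one | COc1cc([C@H]2Oc3cc(O)c(CC=C(C)C)c(O)c3C(=O)[C@@H]2O)ccc1O | target

Total step count: 9. Longest linear sequence: 7 steps (steps 1–4 and 7–9, from 1 to 19).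

Steps most likely to fail:

Step 7. Insertion may be slow at the chromone, whose C2 is deactivated by three oxygen donors, so that the boronic acid is lost by protodeboronation; the ee may also erode if the palladium enolate opens ring C reversibly. The fallback sets out from 10 and 12 and comes back at 16: the C2–C1′ bond would be made without stereocontrol and the centre resolved afterwards. Bromide 12 would be converted into its Grignard reagent (Mg, LiCl, THF) and added to 10 in the presence of CuBr·SMe2 (10 mol%) and Me3SiCl at −78 → −20 °C; aqueous NH4Cl should give racemic 2-[3-methoxy-4-(triisopropylsilyloxy)phenyl]-6-(3-methylbut-2-en-1-yl)-5,7-bis(triisopropylsilyloxy)chroman-4-one F1. Kinetic resolution by asymmetric transfer hydrogenation (RuCl(p-cymene)[(R,R)-TsDPEN], HCO2H/Et3N, to about half conversion) should reduce the (2R)-ketone to the cis-(2R,4R)-chroman-4-ol F2 and leave the (2S)-ketone, which is 16; F2 would be removed by chromatography.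

Step 8. The enolate may expel the O1 aryloxide (racemisation at C2 through the open chalcone) or add to the sulfonimine that the oxidant leaves behind. The fallback sets out from 16 and comes back at 18 and avoids a free enolate. Soft enolisation (Me3SiOTf, Et3N, CH2Cl2, 0 °C) would give the (2S)-4-(trimethylsilyloxy)-2H-chromene F3. Rubottom oxidation with dimethyldioxirane (1.05 equiv, acetone/CH2Cl2, −78 °C) should attack the electron-rich enol ether far faster than the shielded prenyl alkene, again anti to the aryl group, and give the (2R,3R)-3-(trimethylsilyloxy) ketone F4. Citric acid in MeOH at 0 °C would remove only the trimethylsilyl group and give 18.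

Step 3. The two triisopropylsilyloxy groups crowd both the ortho and the para carbon, so dienone 5 may enolise to the 1,1-dimethylallyl phenol before the Cope shift, or the ether may fragment at 200 °C. The fallback sets out from 1 and comes back at 10: the side chain would reach C6 by an ortho-Claisen shift from O5 of a chromone and be completed by olefin cross-metathesis.
- Monosilylation of 1 at the unchelated para OH (i-Pr3SiCl 1.05 equiv, imidazole, CH2Cl2, −20 °C) would give 1-[2,6-dihydroxy-4-(triisopropylsilyloxy)phenyl]ethan-1-one F5.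
- The conditions of step 4 would give 5-hydroxy-7-(triisopropylsilyloxy)-4H-chromen-4-one F6, the two ortho OH groups being equivalent.
- Mitsunobu allylation of the chelated 5-OH (allyl alcohol, PPh3, DIAD, THF) would give 5-(prop-2-en-1-yloxy)-7-(triisopropylsilyloxy)-4H-chromen-4-one F7.
- Claisen rearrangement (PhNEt2, 190 °C) can go only to C6, since the other ortho position is the ring-fusion carbon C4a, and should give 5-hydroxy-6-(prop-2-en-1-yl)-7-(triisopropylsilyloxy)-4H-chromen-4-one F8.
- Cross-metathesis with 2-methylbut-2-ene (second-generation Grubbs catalyst, 5 mol%, 40 °C) would give 5-hydroxy-6-(3-methylbut-2-en-1-yl)-7-(triisopropylsilyloxy)-4H-chromen-4-one F9.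
- Silylation of the 5-OH (i-Pr3SiOTf, 2,6-lutidine, CH2Cl2, 0 °C) would give 10.

**Further compounds**
F1 | step 7 | rac-2-[3-methoxy-4-(triisopropylsilyloxy)phenyl]-6-(3-methylbut-2-en-1-yl)-5,7-bis(triisopropylsilyloxy)-2,3-dihydro-4H-chromen-4-one | COc1cc(C2Oc3cc(O[Si](C(C)C)(C(C)C)C(C)C)c(CC=C(C)C)c(O[Si](C(C)C)(C(C)C)C(C)C)c3C(=O)C2)ccc1O[Si](C(C)C)(C(C)C)C(C)C
F2 | step 7 | (2R,4R)-2-[3-methoxy-4-(triisopropylsilyloxy)phenyl]-6-(3-methylbut-2-en-1-yl)-5,7-bis(triisopropylsilyloxy)-3,4-dihydro-2H-chromen-4-ol | COc1cc([C@@H]2Oc3cc(O[Si](C(C)C)(C(C)C)C(C)C)c(CC=C(C)C)c(O[Si](C(C)C)(C(C)C)C(C)C)c3[C@H](O)C2)ccc1O[Si](C(C)C)(C(C)C)C(C)C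
F3 | step 8 | (2S)-2-[3-methoxy-4-(triisopropylsilyloxy)phenyl]-6-(3-methylbut-2-en-1-yl)-5,7-bis(triisopropylsilyloxy)-4-(trimethylsilyloxy)-2H-chromene | COc1cc([C@H]2Oc3cc(O[Si](C(C)C)(C(C)C)C(C)C)c(CC=C(C)C)c(O[Si](C(C)C)(C(C)C)C(C)C)c3C(O[Si](C)(C)C)=C2)ccc1O[Si](C(C)C)(C(C)C)C(C)C
F4 | step 8 | (2R,3R)-2-[3-methoxy-4-(triisopropylsilyloxy)phenyl]-6-(3-methylbut-2-en-1-yl)-5,7-bis(triisopropylsilyloxy)-3-(trimethylsilyloxy)-2,3-dihydro-4H-chromen-4-one | COc1cc([C@H]2Oc3cc(O[Si](C(C)C)(C(C)C)C(C)C)c(CC=C(C)C)c(O[Si](C(C)C)(C(C)C)C(C)C)c3C(=O)[C@@H]2O[Si](C)(C)C)ccc1O[Si](C(C)C)(C(C)C)C(C)C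
F5 | step 3 | 1-[2,6-dihydroxy-4-(triisopropylsilyloxy)phenyl]ethan-1-one | CC(=O)c1c(O)cc(O[Si](C(C)C)(C(C)C)C(C)C)cc1O
F6 | step 3 | 5-hydroxy-7-(triisopropylsilyloxy)-4H-chromen-4-one | O=c1ccoc2cc(O[Si](C(C)C)(C(C)C)C(C)C)cc(O)c12
F7 | step 3 | 5-(prop-2-en-1-yloxy)-7-(triisopropylsilyloxy)-4H-chromen-4-one | C=CCOc1cc(O[Si](C(C)C)(C(C)C)C(C)C)cc2occc(=O)c12
F8 | step 3 | 5-hydroxy-6-(prop-2-en-1-yl)-7-(triisopropylsilyloxy)-4H-chromen-4-one | C=CCc1c(O[Si](C(C)C)(C(C)C)C(C)C)cc2occc(=O)c2c1O
F9 | step 3 | 5-hydroxy-6-(3-methylbut-2-en-1-yl)-7-(triisopropylsilyloxy)-4H-chromen-4-one | CC(C)=CCc1c(O[Si](C(C)C)(C(C)C)C(C)C)cc2occc(=O)c2c1O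
A1 | direct plan | 2-hydroxy-1-[6-hydroxy-2,4-bis(methoxymethoxy)-3-(3-methylbut-2-en-1-yl)phenyl]ethan-1-one | O=C(CO)c1c(O)cc(OCOC)c(CC=C(C)C)c1OCOC
A2 | direct plan | rac-2-[3-methoxy-4-(methoxymethoxy)phenyl]-6,8-bis(methoxymethoxy)-7-(3-methylbut-2-en-1-yl)-2H-1,3-benzodioxepin-5(4H)-one | COCOc1ccc(C2OCC(=O)c3c(OCOC)c(CC=C(C)C)c(OCOC)cc3O2)cc1OC
A3 | direct plan | (2R,3R)-3-hydroxy-2-[3-methoxy-4-(methoxymethoxy)phenyl]-5,7-bis(methoxymethoxy)-6-(3-methylbut-2-en-1-yl)-2,3-dihydro-4H-chromen-4-one | COCOc1ccc([C@H]2Oc3cc(OCOC)c(CC=C(C)C)c(OCOC)c3C(=O)[C@@H]2O)cc1OC
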